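## Structural features

The target is a germacranolide: a ten-membered carbocycle C1–C10 with a Z trisubstituted alkene C1=C10 (methyl C14 on C10) and an E trisubstituted alkene C4=C5 (methyl C15 on C4), cis-fused across C6–C7 to an α-methylene-γ-butyrolactone (lactone oxygen on C6, C11 on C7, C12 carbonyl, C13 methylene). C6, C7, C8 and C9 are four contiguous oxygenated stereocentres (6S,7S,8S,9R): the lactone oxygen, a tertiary carbinol, a free secondary alcohol and an allylic angelate, the (Z)-2-methylbut-2-enoate. The fragile groups are the exo-methylene lactone (conjugate addition), the tertiary β-hydroxy lactone (elimination to a butenolide, retro-aldol cleavage), the angelate (isomerisation to the tiglate, migration to O8), the allylic C6–O and C9–O bonds, and the 1,5-diene (transannular cyclisation in acid, Cope rearrangement on strong heating). The real difficulty lies in three places: the C6/C7 pair with its fully substituted C7 in the right relation to C8 and C9, the distinction between the neighbouring oxygens O8 and O9, and closure of a strained ring that holds one Z and one E alkene. The key step exploits the fact that the lactone carbons C11 and C12 sit on two vicinal oxygen-bearing carbons: this is the pattern left when a ketene adds across a C6=C7 enol ether and one oxygen is inserted next to the carbonyl, the tertiary O7 being the enol ether oxygen itself. A second feature makes that step dependable: the C5–C10 segment has the constitution and configuration of 2-deoxy-D-galactose (C5 anomeric carbon, C7 the C-3 carbonyl, O9 the ring oxygen, O10 the primary oxygen), so the enol ether can be placed inside a 1,6-anhydropyranose. An open-chain α-alkoxy ketone would not serve: on kinetic enolisation it would give mainly the enol ether with C5 cis to the enol oxygen, the opposite of what is needed; it would be a β-keto acetal prone to eliminate; and an O8/O9 acetonide would leave the two oxygens undistinguished. In the ring the enol ether geometry is forced, one face is covered by the anhydro bridge, and O9 is the ring oxygen while O8 carries its own silyl group.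

## Logic of the disconnections

**34 back to 33, then to 30 and 31.** The C9–O acyl bond and the O8–Si bond are cut last. The angelate is the group most easily isomerised and cleaved, so it is attached only after all basic and nucleophilic steps, and O8 stays silylated so that O9 is the only hydroxyl that can be acylated. The gain is a mono-alcohol 30 and the simple acid 31. The forward steps must acylate without Z to E loss in the presence of the methylene lactone and must remove the last silyl group without base.

**30 back to 29, 27 and 26.** The C11–C13 bond of the exo-methylene is cut (and the O9–Si bond kept). The methylene lactone would not survive ylides and organometallic reagents, so it is made after ring closure. The gain is a plain lactone in 26. The forward step has to enolise a β-hydroxy lactone without expelling O7, which requires the alkoxide–enolate dianion.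

**26 back to 25.** The C1=C10 double bond is cut by retro-metathesis. Closing the ring at the Z alkene lets ring strain select the cis geometry, while the E alkene is fixed beforehand in the open chain. The gain is the acyclic diene 25. The demand is severe: a ruthenium carbene must engage a hindered 1,1-disubstituted alkene under high dilution.

**25 back to 24, 23, 22 and 21.** The C10=CH2 and C10–C14 bonds are cut. C10 arrives from the sugar as a CH2–O carbon. The gain is 21, which carries only silyl ethers at C9 and C10. The forward steps must oxidise the primary silyl ether beside the secondary one and add a methyl group to an aldehyde without touching the lactone.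

**21 back to 20, 19, then 17 and 18; 17 back to 15 and 16.** The C2–C3 bond and the C4=C5 π bond are cut in one retro-[3,3] step, then the C4–C5 σ bond. A chair sigmatropic transition state is the most reliable source of an E trisubstituted alkene, and it brings C1–C4 and C15 from two small reagents. The gain is the aldehyde 15. The demands are 1,2-addition to the aldehyde only, vinyl transfer to a hindered secondary alcohol, and high E selectivity.

**15 back to 14, 13 and 12.** The two acetal bonds C5–O9 and C5–O10 are re-formed in the retro sense. The anhydro bridge is at once the protecting group of the C5 aldehyde, of O9 and of O10; its opening frees O9 and O10 while O8 remains silylated. The gain is the compact tricyclic lactone 12. The forward step must open an acetal that is deactivated by the neighbouring acyloxy group.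

**12 back to 11 and 10.** The two C11–Cl bonds are restored and the C12–O6 bond is cut. The chlorines make the ketene reactive and fix which carbon migrates. The gain is that the lactone becomes a cyclobutanone. The forward steps need oxygen insertion on the C6 side with retention, and dechlorination without loss of O7.

**10 back to 7 and 9 (9 from 8).** The C6–C12 and C7–C11 bonds are cut. This removes both lactone carbons and both new stereocentres at once and leaves an enol ether whose oxygen is the future tertiary O7. The forward step needs the right regiochemistry, the enol ether geometry with C5 cis to C8, and attack on one face only; the ring of 7 supplies the last two.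

**7 back to 6, 5, 4, 3 and 1 (via 2).** The O7–Si bond, the C7 carbonyl, the O8–Si bond, the C6–I bond and the C5–O10 bond are cut in turn. The chiral pool compound 1 supplies C8 and C9 with the right configuration and every oxygen of the C5–C10 segment. The demands are kinetic enolisation towards C6, silylation of the equatorial hydroxyl only, and a trans-diaxial iodocyclisation.

## Other disconnections considered

**Alternative 1:** The cut is the C8–C9 bond of the ring. In the forward sense the seco dialdehyde A1 (C8 aldehyde on the lactone-bearing C7, Z enal at C9) would be coupled reductively by a one-electron donor of divalent samarium or divalent vanadium to give the ten-membered diol A2.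
- In its favour: ring closure and both secondary carbinols come in one step; the bond formed lies between sp3 carbons, so both alkene geometries can be set beforehand in the open chain; the diol arrives unprotected.
- Against it here: the C8 aldehyde is neopentylic and has an α-alkoxy group on C7, and a ketyl with an α-leaving group tends to expel it. The enal can couple through C1 instead of C9 or lose its Z geometry at the radical-anion stage. Four diastereomeric diols are possible and one is wanted. Nothing distinguishes O8 from O9 afterwards. A1 still needs the C6/C7 lactone carbinol from another source.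
- Comparison on structure: the chosen plan takes C8 and C9 unchanged from 1 and sets C6/C7 under bicyclic control, whereas A2 needs macrocyclic control of two new centres.
- Comparison on mechanism: both ring closures are the least certain steps of their routes. The alternative is the equal of the chosen plan in ring-closure risk and the better in that no alkene geometry is created in the ring-closing event.
- Comparison on step economy: the alternative is the better after ring closure, since the diol needs no unveiling, but gives this back in the selective acylation of O9.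

**Alternative 2:** The cuts are the C7–C11 and C7–C8 bonds. In the forward sense the alkynyl Grignard reagent A4 adds to the acylsilane carbon of silyl glyoxylate A3, a 1,2-Brook shift moves silicon to oxygen, and the resulting magnesium enolate adds to aldehyde A5 to give A6; no ring is closed.
- In its favour: three simple pieces are joined in one flask; the tertiary O7 arrives silylated; C9 comes from the chiral pool; the alkyne is a latent C11–C13 unit for a later carbonylative lactonisation; O8 (free) and O9 (benzyl-type ether) are distinguished from the start, which is the equal of the chosen plan.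
- Against it here: C6 is not part of A6 and would have to be created later by addition to an aldehyde beside the quaternary C7 with no ring to guide it. The aldol step must control C7 and C8 relative to C9 through enolate geometry and chelation. The ester must be reduced next to a tertiary silyl ether.
- Comparison on structure: both key steps set two stereocentres, the chosen one C6/C7 on a rigid bicycle with C8/C9 inherited, the alternative C7/C8 in an open chain with C9 inherited and C6 postponed.
- Comparison on mechanism: an anionic cascade stands against a concerted cycloaddition; only the cycloaddition ties the C6–O and C7–O relationship to a suprafacial event.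
- Comparison on step economy: the alternative is the better up to its key intermediate (one step against six, and free of tin), and the worse afterwards, because C6, C5 and the lactone remain to be built.

**Alternative 3:** The cuts are C4–C5 and C1–C10, seen as two bonds of a cyclobutane. In the forward sense irradiation of the lactone-fused cyclohexenone A7 with the cyclobutene A8 gives the head-to-tail photoadduct A9. Heating would then cleave the C5–C10 and C1–C4 bonds of the cyclobutane and open the ten-membered 1,5-diene with C9 as a ketone.
- In its favour: no medium-ring cyclisation is needed; both trisubstituted alkenes come from one fragmentation; C6–C8 are handled on a six-membered ring; the C9 ketone distinguishes O9 from the acetonide-protected O7/O8.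
- Against it here: the regiochemistry and face selectivity of the photocycloaddition are open. The alkene geometries are dictated by the configuration of A9 and the course of the cycloreversion, not chosen freely, and the Z/E pair must be the one delivered. The temperature of cycloreversion lies where a 1,5-diene can undergo Cope rearrangement to a divinylcyclohexane. The C9 ketone must be reduced stereoselectively. A7, with three stereocentres, needs its own route.
- Comparison on structure: the alternative solves the ring and leaves the C6/C7 problem inside A7; the chosen plan does the reverse.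
- Comparison on mechanism: the alternative is the better in that it avoids the macrocyclisation, which is the weakest step of the chosen plan, and in atom economy. The chosen plan is the better in predictable C6/C7 stereochemistry and in mild conditions for the sensitive diene.
- Comparison on step economy: the two are about equal once the synthesis of A7 is counted.

Key step: step 6

**Assumptions and remarks**
- Germacrane numbering is used for all compounds. In the sugar names of 1–7, C-1 = C5, C-2 = C6, C-3 = C7, C-4 = C8, C-5 = C9, C-6 = C10.
- The target SMILES is read as (6S,7S,8S,9R), 1(10)Z, 4E, with a (Z)-2-methylbut-2-enoate on O9.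
- Compounds 7 and 10 keep the C5–C10 carbon skeleton and all oxygen positions of an open-chain enol ether and its cycloadduct; only the protecting groups differ (C5 acetal, O9 and O10 tied in one anhydro bridge; Me3Si on O7; TBS on O8).
- The tertiary Me3Si ether on O7 is assumed to survive steps 6–8 and to be cleaved in step 9. If it is lost earlier, the free tertiary alcohol goes through the same steps.
- Dichloroketene is made from 8 with Et3N and not with zinc, because zinc chloride would ionise the allylic acetal of 7.
- Compounds 1, 8, 16, 18 and 31 are commercial.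

## Route

Step 1
Reactants: 1 D-galactal
Product: 3 1,6-anhydro-2-deoxy-2-iodo-β-D-galactopyranose, via 6-O-tributylstannyl-D-galactal 2 (not isolated)
Conditions: (Bu3Sn)2O, 3 Å MS, MeCN, reflux; then I2, CH2Cl2, 0 °C
Reagents that add atoms: iodine, [I][I]
Why: Iodoetherification of the glycal: the tin alkoxide raises the nucleophilicity of O10, iodine adds to C6 from the α face and O10 closes on C5 from the β face (trans-diaxial opening of the iodonium ion). This fixes the 1,6-anhydro bridge on the β face.

Step 2
Reactants: 3 1,6-anhydro-2-deoxy-2-iodo-β-D-galactopyranose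
Product: 4 1,6-anhydro-2-deoxy-β-D-lyxo-hexopyranose
Conditions: H2 (1 atm), palladium on carbon (Pd/C), Et3N, MeOH, rt
Reagents that add atoms: none
Why: Catalytic hydrogenolysis of the secondary C–I bond; the bicyclic acetal and the diol are inert and no stereocentre is touched.

Step 3
Reactants: 4 1,6-anhydro-2-deoxy-β-D-lyxo-hexopyranose
Product: 5 1,6-anhydro-4-O-(tert-butyldimethylsilyl)-2-deoxy-β-D-lyxo-hexopyranose
Conditions: TBSCl, imidazole, DMF, 0 °C
Reagents that add atoms: tert-butyldimethylsilyl chloride, CC(C)(C)[Si](C)(C)Cl
Why: Selective silylation: the C8 hydroxyl is equatorial and open, while the axial C7 hydroxyl lies under the anhydro bridge and is shielded.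

Step 4
Reactants: 5 1,6-anhydro-4-O-(tert-butyldimethylsilyl)-2-deoxy-β-D-lyxo-hexopyranose
Product: 6 1,6-anhydro-4-O-(tert-butyldimethylsilyl)-2-deoxy-β-D-threo-hexopyranos-3-ulose
Conditions: Dess–Martin periodinane, CH2Cl2, 0 °C → rt
Reagents that add atoms: none
Why: Dess–Martin oxidation of the hindered axial alcohol under non-basic conditions, so the acetal oxygen β to the new ketone is not eliminated.

Step 5
Reactants: 6 1,6-anhydro-4-O-(tert-butyldimethylsilyl)-2-deoxy-β-D-threo-hexopyranos-3-ulose
Product: 7 1,6-anhydro-4-O-(tert-butyldimethylsilyl)-2-deoxy-3-O-(trimethylsilyl)-β-D-threo-hex-2-enopyranose (C6=C7 silyl enol ether)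
Conditions: LiN(iPr)2 (LDA) added to 6 and Me3SiCl, THF, −78 °C
Reagents that add atoms: trimethylsilyl chloride, C[Si](C)(C)Cl
Why: Kinetic deprotonation at the C6 methylene (not at the hindered, oxygen-bearing C8–H) with silylation in situ; the short enolate lifetime suppresses β-elimination of the C5 acetal oxygen. Because the double bond is in the ring, C5 is necessarily cis to C8.

Step 6
Reactants: 7 1,6-anhydro-4-O-(tert-butyldimethylsilyl)-2-deoxy-3-O-(trimethylsilyl)-β-D-threo-hex-2-enopyranose; 8 dichloroacetyl chloride
Product: 10 2,2-dichloro-3-(trimethylsiloxy)cyclobutanone fused to the α face of the anhydropyranose (C12 carbonyl on C6; C11 on C7), via dichloroketene 9 (not isolated)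
Conditions: Et3N, hexane/Et2O, slow addition of 8, 0 °C → rt
Reagents that add atoms: none
Why: Et3N dehydrochlorinates 8 to dichloroketene 9, which adds to the electron-rich C6=C7 silyl enol ether in a concerted, asynchronous [2+2] cycloaddition: the ketene carbonyl carbon C12 bonds first to the nucleophilic C6 and the CCl2 carbon C11 then closes onto the siloxy-bearing C7. The closest known reaction type is the cycloaddition of dichloroketene to silyl enol ethers, which gives 2,2-dichloro-3-siloxycyclobutanones. The four-membered ring is closed by this intermolecular cycloaddition itself (both new bonds, C6–C12 and C7–C11, form in one event) and is cis-fused to the pyranose. C6 and C7 are set together: suprafacial addition to the endocyclic enol ether, in which C5 and C8 are cis, fixes their relative configuration. Their absolute configuration follows from attack on the exo (α) face, because the endo (β) face is covered by the C10–O10 bridge and flanked by the C8 silyloxy group. The step needs regioselectivity, secured by the polarisation of the enol ether, and face selectivity, secured by the bicyclic framework; there is no second alkene to compete. The amine method keeps zinc chloride away from the allylic acetal and the silyl enol ether.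

Step 7
Reactants: 10 2,2-dichloro-3-(trimethylsiloxy)cyclobutanone fused to the α face of the anhydropyranose
Product: 11 α,α-dichloro-γ-lactone on the anhydropyranose (O6–C12(=O)–C11Cl2–C7)
Conditions: mCPBA, NaHCO3, CH2Cl2, 0 °C → rt
Reagents that add atoms: 3-chloroperoxybenzoic acid, OOC(=O)c1cccc(Cl)c1
Why: Baeyer–Villiger oxidation of a strained, electron-poor ketone; the chlorine-free C6 migrates with retention, so oxygen enters only between C12 and C6 and the C6 configuration is kept.

Step 8
Reactants: 11 α,α-dichloro-γ-lactone on the anhydropyranose
Product: 12 γ-lactone on the anhydropyranose (C11 as CH2; C7 OSiMe3; C8 OTBS)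
Conditions: Bu3SnH, AIBN (cat.), PhMe, 80 °C
Reagents that add atoms: none
Why: Radical-chain dechlorination of an α,α-dichloro ester; a radical at C11 (not an enolate) does not expel the β-siloxy group on C7.

Step 9
Reactants: 12 γ-lactone on the anhydropyranose
Product: 13 open-chain lactone triol with C5 as 1,3-dithian-2-yl (C7 OH; C8 OTBS; C9 OH; C10 OH)
Conditions: HS(CH2)3SH, BF3·OEt2, CH2Cl2, −20 → 0 °C; aq. NaHCO3
Reagents that add atoms: propane-1,3-dithiol, SCCCS
Why: Lewis-acid transthioacetalisation: BF3 ionises the strained bicyclic acetal and the dithiol captures C5 twice, so the 1,3-dithiane forms irreversibly and O9–H and O10–H are released. The tertiary Me3Si ether is cleaved under the same conditions; the secondary TBS ether and the γ-lactone should remain.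

Step 10
Reactants: 13 open-chain lactone triol with C5 as 1,3-dithian-2-yl
Product: 14 9,10-bis-O-triethylsilyl ether of 13
Conditions: Et3SiCl, imidazole, DMAP (cat.), DMF, 0 °C → rt
Reagents that add atoms: triethylsilyl chloride, CC[Si](CC)(CC)Cl
Why: Silylation of the primary and the secondary hydroxyl; the tertiary C7–OH is too hindered for a silyl chloride with imidazole.

Step 11
Reactants: 14 9,10-bis-O-triethylsilyl ether of 13
Product: 15 C5 aldehyde (lactone oxygen on the α-carbon C6)
Conditions: MeI, CaCO3, MeCN/H2O, 45 °C
Reagents that add atoms: water, O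
Why: Alkylative hydrolysis of the dithiane (S-methylation, then water) under buffered, near-neutral conditions that spare the silyl ethers and the lactone.

Step 12
Reactants: 15 C5 aldehyde; 16 isopropenylmagnesium bromide
Product: 17 C5 isopropenyl carbinol (both C5 epimers)
Conditions: THF, −78 °C; aq. NH4Cl
Reagents that add atoms: none
Why: Grignard 1,2-addition to the aldehyde at −78 °C, much faster than attack on the lactone; one equivalent is consumed by the C7–OH. Both C5 epimers are used, since C5 becomes sp2 in step 13.

Step 13
Reactants: 17 C5 isopropenyl carbinol; 18 ethyl vinyl ether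
Product: 20 (4E)-C1 aldehyde (C6–C5H=C4(CH3)–C3H2–C2H2–C1HO), via C5 allyl vinyl ether 19 (not isolated)
Conditions: Pd(OCOCF3)2 (cat.), 4,7-diphenyl-1,10-phenanthroline, Et3N, 18 as solvent, 50 °C; then PhMe, 125 °C (sealed tube)
Reagents that add atoms: none
Why: Palladium-catalysed transfer vinylation of the secondary allylic alcohol under amine buffering (no acetal formation with the C7–OH), then aliphatic Claisen rearrangement. The chair transition state with the bulky C6 substituent pseudo-equatorial forms the C2–C3 bond and should give mainly the E C4=C5 alkene.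

Step 14
Reactants: 20 (4E)-C1 aldehyde
Product: 21 (4E)-diene with terminal C1=CH2
Conditions: Ph3PCH3Br, KOtBu, THF, 0 °C
Reagents that add atoms: methyltriphenylphosphonium bromide, C[P+](c1ccccc1)(c1ccccc1)c1ccccc1.[Br-]
Why: Wittig methylenation of an unhindered aldehyde; excess ylide covers the C7–OH and the lactone is not attacked at this temperature.

Step 15
Reactants: 21 (4E)-diene with terminal C1=CH2
Product: 22 C10 aldehyde (C9 OSiEt3 kept)
Conditions: (COCl)2, DMSO, CH2Cl2, −78 → −30 °C; then Et3N
Reagents that add atoms: none
Why: Swern oxidation applied directly to the silyl ether: the chlorosulfonium salt attacks the primary O–SiEt3 oxygen and converts it to the aldehyde, while the secondary triethylsilyl ether is too hindered to react.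

Step 16
Reactants: 22 C10 aldehyde
Product: 23 C10 methyl carbinol (both C10 epimers)
Conditions: MeTi(OiPr)3, THF, −40 → 0 °C
Reagents that add atoms: methyltitanium triisopropoxide, C[Ti](OC(C)C)(OC(C)C)OC(C)C
Why: The methyltitanium reagent adds to aldehydes but not to lactones; the new C10 carbinol centre is removed in step 17.

Step 17
Reactants: 23 C10 methyl carbinol
Product: 24 C10 methyl ketone (C14 in place)
Conditions: Dess–Martin periodinane, pyridine, CH2Cl2, 0 °C → rt
Reagents that add atoms: none
Why: Dess–Martin oxidation of the secondary alcohol; the tertiary C7–OH, the alkenes and the silyl ethers are inert and the α-silyloxy centre C9 is not epimerised under buffered conditions.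

Step 18
Reactants: 24 C10 methyl ketone
Product: 25 diene for ring closure (isopropenyl group on C9; terminal C1=CH2)
Conditions: Ph3PCH3Br, KOtBu, THF, 0 °C → rt
Reagents that add atoms: methyltriphenylphosphonium bromide, C[P+](c1ccccc1)(c1ccccc1)c1ccccc1.[Br-]
Why: Wittig methylenation of an α-silyloxy methyl ketone, an activated ketone; the low temperature limits enolisation towards C9.

Step 19
Reactants: 25 diene for ring closure
Product: 26 (1(10)Z,4E)-germacradienolide with C7 OH, C8 OTBS, C9 OSiEt3 and C11 as CH2
Conditions: second-generation Hoveyda–Grubbs catalyst RuCl2(H2IMes)(=CH-C6H4-2-OiPr) (cat.), PhMe, 80 °C, high dilution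
Reagents that add atoms: none
Why: Ring-closing metathesis: the ruthenium carbene loads on the monosubstituted C1 alkene and closes onto the 1,1-disubstituted C10 alkene with loss of ethene. The cis-fused lactone turns both chains to the same side, and in a ten-membered ring the new trisubstituted alkene is expected with the ring bonds cis, which is the 1(10)Z geometry.

Step 20
Reactants: 26 (1(10)Z,4E)-germacradienolide
Product: 27 11-(dimethylaminomethyl) lactone (C11 epimers)
Conditions: LiN(iPr)2 (2.3 equiv), THF, −78 °C; then CH2=NMe2 I, −78 → 0 °C
Reagents that add atoms: dimethylmethyleneiminium iodide (Eschenmoser's salt), C=[N+](C)C.[I-]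
Why: Two equivalents of base give the alkoxide–enolate dianion of the β-hydroxy lactone, which cannot expel the C7 oxygen; Mannich-type aminomethylation then occurs at C11.

Step 21
Reactants: 27 11-(dimethylaminomethyl) lactone
Product: 29 11(13)-methylene lactone (C8 OTBS; C9 OSiEt3), via C13 trimethylammonium iodide 28 (not isolated)
Conditions: MeI, MeOH, rt; then NaHCO3, CH2Cl2/H2O
Reagents that add atoms: none
Why: Quaternisation of the amine and E1cB loss of trimethylamine under mild base give the exo-methylene lactone.

Step 22
Reactants: 29 11(13)-methylene lactone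
Product: 30 C9 alcohol (C8 OTBS kept)
Conditions: PPTS (cat.), MeOH/CH2Cl2, 0 °C
Reagents that add atoms: none
Why: Acid-catalysed methanolysis removes the secondary triethylsilyl ether far faster than the hindered TBS ether; the acid is too weak to trigger transannular cyclisation of the diene.

Step 23
Reactants: 30 C9 alcohol; 31 angelic acid
Product: 33 8-O-TBS ether of the target (angelate on O9), via angelic 2,4,6-trichlorobenzoic anhydride 32 (not isolated)
Conditions: 2,4,6-Cl3C6H2COCl, Et3N, PhMe, rt; then 30, 70 °C
Reagents that add atoms: none
Why: Yamaguchi esterification without a nucleophilic catalyst: the mixed anhydride acylates the only reactive hydroxyl, since the C7–OH is tertiary. The absence of DMAP and of strong base should keep the Z geometry of the angelate.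

Step 24
Reactants: 33 8-O-TBS ether of the target
Product: 34 target, (6S,7S,8S,9R,1(10)Z,4E)-9-angeloyloxy-7,8-dihydroxygermacra-1(10),4,11(13)-trien-12,6-olide
Conditions: HF·pyridine, pyridine, THF, 0 °C → rt
Reagents that add atoms: none
Why: Fluoride cleaves the Si–O bond under mildly acidic, non-basic conditions, so neither acyl migration from O9 to O8 nor conjugate addition to the methylene lactone is expected.

## Compound list

1 | D-galactal (1,5-anhydro-2-deoxy-D-lyxo-hex-1-enitol) | OC[C@H]1OC=C[C@@H](O)[C@H]1O | starting material
2 | 6-O-tributylstannyl-D-galactal | CCCC[Sn](CCCC)(CCCC)OC[C@H]1OC=C[C@@H](O)[C@H]1O | intermediate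
3 | 1,6-anhydro-2-deoxy-2-iodo-β-D-galactopyranose | C1O[C@H]2[C@H](I)[C@@H](O)[C@@H](O)[C@@H]1O2 | intermediate
4 | 1,6-anhydro-2-deoxy-β-D-lyxo-hexopyranose | C1O[C@H]2C[C@@H](O)[C@@H](O)[C@@H]1O2 | intermediate
5 | 1,6-anhydro-4-O-(tert-butyldimethylsilyl)-2-deoxy-β-D-lyxo-hexopyranose | C1O[C@H]2C[C@@H](O)[C@@H](O[Si](C)(C)C(C)(C)C)[C@@H]1O2 | intermediate
6 | 1,6-anhydro-4-O-(tert-butyldimethylsilyl)-2-deoxy-β-D-threo-hexopyranos-3-ulose | C1O[C@H]2CC(=O)[C@@H](O[Si](C)(C)C(C)(C)C)[C@@H]1O2 | intermediate
7 | 1,6-anhydro-4-O-(tert-butyldimethylsilyl)-2-deoxy-3-O-(trimethylsilyl)-β-D-threo-hex-2-enopyranose (C6=C7 silyl enol ether; key-step precursor) | C1O[C@H]2C=C(O[Si](C)(C)C)[C@@H](O[Si](C)(C)C(C)(C)C)[C@@H]1O2 | intermediate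
8 | dichloroacetyl chloride | ClC(Cl)C(Cl)=O | starting material
9 | dichloroketene | O=C=C(Cl)Cl | intermediate
10 | 2,2-dichloro-3-(trimethylsiloxy)cyclobutanone cis-fused to the α face of the anhydropyranose (C12=O on C6, C11Cl2 on C7, C8 OTBS; key-step product) | C1O[C@H]2[C@@H]3C(=O)C(Cl)(Cl)[C@]3(O[Si](C)(C)C)[C@@H](O[Si](C)(C)C(C)(C)C)[C@@H]1O2 | intermediate
11 | α,α-dichloro-γ-lactone on the anhydropyranose (O6–C12(=O)–C11Cl2–C7; C7 OSiMe3; C8 OTBS) | C1O[C@H]2[C@@H]3OC(=O)C(Cl)(Cl)[C@]3(O[Si](C)(C)C)[C@@H](O[Si](C)(C)C(C)(C)C)[C@@H]1O2 | intermediate
12 | γ-lactone on the anhydropyranose (C11 H2; C7 OSiMe3; C8 OTBS) | C1O[C@H]2[C@@H]3OC(=O)C[C@]3(O[Si](C)(C)C)[C@@H](O[Si](C)(C)C(C)(C)C)[C@@H]1O2 | intermediate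
13 | open-chain lactone triol: 1,3-dithian-2-yl (C5) on C6, C7 OH, C8 OTBS, C9 OH, C10 OH | OC[C@@H](O)[C@H](O[Si](C)(C)C(C)(C)C)[C@@]1(O)CC(=O)O[C@H]1C2SCCCS2 | intermediate
14 | 9,10-bis-O-triethylsilyl ether of 13 | CC[Si](CC)(CC)OC[C@@H](O[Si](CC)(CC)CC)[C@H](O[Si](C)(C)C(C)(C)C)[C@@]1(O)CC(=O)O[C@H]1C2SCCCS2 | intermediate
15 | C5 aldehyde (C6 bears the lactone oxygen) | CC[Si](CC)(CC)OC[C@@H](O[Si](CC)(CC)CC)[C@H](O[Si](C)(C)C(C)(C)C)[C@@]1(O)CC(=O)O[C@H]1C=O | intermediate
16 | isopropenylmagnesium bromide | C=C(C)[Mg]Br | starting material
17 | C5 isopropenyl carbinol (C4, C3, C15 added; both C5 epimers) | CC[Si](CC)(CC)OC[C@@H](O[Si](CC)(CC)CC)[C@H](O[Si](C)(C)C(C)(C)C)[C@@]1(O)CC(=O)O[C@H]1C(O)C(C)=C | intermediate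
18 | ethyl vinyl ether | C=COCC | starting material
19 | C5 O-vinyl ether of 17 | CC[Si](CC)(CC)OC[C@@H](O[Si](CC)(CC)CC)[C@H](O[Si](C)(C)C(C)(C)C)[C@@]1(O)CC(=O)O[C@H]1C(OC=C)C(C)=C | intermediate
20 | (4E)-C1 aldehyde, chain C6–C5H=C4(CH3)–C3H2–C2H2–C1HO | CC[Si](CC)(CC)OC[C@@H](O[Si](CC)(CC)CC)[C@H](O[Si](C)(C)C(C)(C)C)[C@@]1(O)CC(=O)O[C@H]1/C=C(\C)CCC=O | intermediate
21 | (4E)-diene with terminal C1=CH2 | CC[Si](CC)(CC)OC[C@@H](O[Si](CC)(CC)CC)[C@H](O[Si](C)(C)C(C)(C)C)[C@@]1(O)CC(=O)O[C@H]1/C=C(\C)CCC=C | intermediate
22 | C10 aldehyde (C9 OSiEt3) | O=C[C@@H](O[Si](CC)(CC)CC)[C@H](O[Si](C)(C)C(C)(C)C)[C@@]1(O)CC(=O)O[C@H]1/C=C(\C)CCC=C | intermediate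
23 | C10 methyl carbinol (both C10 epimers) | CC(O)[C@@H](O[Si](CC)(CC)CC)[C@H](O[Si](C)(C)C(C)(C)C)[C@@]1(O)CC(=O)O[C@H]1/C=C(\C)CCC=C | intermediate
24 | C10 methyl ketone | CC(=O)[C@@H](O[Si](CC)(CC)CC)[C@H](O[Si](C)(C)C(C)(C)C)[C@@]1(O)CC(=O)O[C@H]1/C=C(\C)CCC=C | intermediate
25 | diene for ring closure (isopropenyl on C9, terminal C1=CH2) | C=C(C)[C@@H](O[Si](CC)(CC)CC)[C@H](O[Si](C)(C)C(C)(C)C)[C@@]1(O)CC(=O)O[C@H]1/C=C(\C)CCC=C | intermediate
26 | (1(10)Z,4E)-germacradien-12,6-olide with C7 OH, C8 OTBS, C9 OSiEt3, C11 H2 | C1C(=O)O[C@H]2/C=C(\C)CC/C=C(/C)[C@@H](O[Si](CC)(CC)CC)[C@H](O[Si](C)(C)C(C)(C)C)[C@@]12O | intermediate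
27 | 11-(dimethylaminomethyl) derivative of 26 (C11 epimers) | CN(C)CC1C(=O)O[C@H]2/C=C(\C)CC/C=C(/C)[C@@H](O[Si](CC)(CC)CC)[C@H](O[Si](C)(C)C(C)(C)C)[C@@]12O | intermediate
28 | C13 trimethylammonium iodide of 27 | C[N+](C)(C)CC1C(=O)O[C@H]2/C=C(\C)CC/C=C(/C)[C@@H](O[Si](CC)(CC)CC)[C@H](O[Si](C)(C)C(C)(C)C)[C@@]12O.[I-] | intermediate
29 | 11(13)-methylene lactone with C8 OTBS and C9 OSiEt3 | C=C1C(=O)O[C@H]2/C=C(\C)CC/C=C(/C)[C@@H](O[Si](CC)(CC)CC)[C@H](O[Si](C)(C)C(C)(C)C)[C@@]12O | intermediate
30 | C9 alcohol (C8 OTBS) | C=C1C(=O)O[C@H]2/C=C(\C)CC/C=C(/C)[C@@H](O)[C@H](O[Si](C)(C)C(C)(C)C)[C@@]12O | intermediate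
31 | angelic acid, (Z)-2-methylbut-2-enoic acid | C/C=C(/C)C(=O)O | starting material
32 | angelic 2,4,6-trichlorobenzoic anhydride | C/C=C(/C)C(=O)OC(=O)c1c(Cl)cc(Cl)cc1Cl | intermediate
33 | 8-O-TBS ether of the target | C=C1C(=O)O[C@H]2/C=C(\C)CC/C=C(/C)[C@@H](OC(=O)/C(C)=C\C)[C@H](O[Si](C)(C)C(C)(C)C)[C@@]12O | intermediate
34 | CNP0303917.1, (6S,7S,8S,9R,1(10)Z,4E)-9-angeloyloxy-7,8-dihydroxygermacra-1(10),4,11(13)-trien-12,6-olide | C=C1C(=O)O[C@H]2/C=C(\C)CC/C=C(/C)[C@@H](OC(=O)/C(C)=C\C)[C@H](O)[C@@]12O | target

## Step count and least certain steps

Total: 24 steps. Longest linear sequence: 24 steps, from 1 to 34; the other numbered starting materials are used as bought.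

**Step 19 (ring-closing metathesis).** Oligomerisation through the unhindered C1 alkene may outrun ring closure, because the isopropenyl group on C9 is flanked by two silyloxy-bearing carbons and is slow to enter the ruthenacycle. Closure to the isomer with the ring bonds trans, or migration of the C1 alkene before closure, is also possible.
Fallback, an intramolecular Wittig reaction, from 20 to 26:
- NaBH4 in MeOH reduces the C1 aldehyde to the primary C1 alcohol F1.
- I2, PPh3 and imidazole give the C1 iodide F2.
- Swern conditions convert the primary triethylsilyl ether into the C10 aldehyde F3.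
- MeTi(OiPr)3 gives the C10 methyl carbinol F4.
- Dess–Martin periodinane gives the iodo methyl ketone F5.
- PPh3 in MeCN at 70 °C gives the C1 triphenylphosphonium iodide F6.
- KN(SiMe3)2 in PhMe under high dilution forms the ylide, which closes onto the activated α-silyloxy methyl ketone and rejoins the route at 26. A ring-closing Wittig reaction can only give the cis ring alkene.

**Step 6 (key step).** Oligomerisation of the ketene may compete if the hindered enol ether reacts slowly. Loss of the Me3Si group from 7 or from 10 would be followed by retro-aldol opening of the cyclobutanone. Face selectivity is not in doubt.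
Fallback, a stepwise annulation with the same stereochemical logic (exo attack twice), from 7 to 13:
- Rubottom oxidation (mCPBA, then mild acid) puts a hydroxyl on C6 from the α face and gives the 1,6-anhydro-4-O-TBS-β-D-xylo-hexopyranos-3-ulose F7.
- The lithium enolate of tert-butyl acetate adds to the C7 ketone from the α face to give the tert-butyl ester diol F8.
- CF3CO2H in CH2Cl2 closes the γ-lactone onto O6 to give the C7-hydroxy lactone F9.
- F9 is opened under the conditions of step 9 and rejoins the route at 13.

**Step 9 (opening of the anhydro acetal).** The acetal is deactivated by the acyloxy group on C6, so opening may stop at the cyclic monothioacetal stage, and longer exposure to BF3 would begin to remove the C8 TBS ether.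
Fallback, a stepwise opening, from 12 to 13:
- PhSSiMe3 and ZnI2 open only the anhydro bridge and give the phenyl 1-thiopyranoside F10 with free O10–H.
- NBS in aqueous acetone hydrolyses it to the pyranose lactol F11.
- Propane-1,3-dithiol and BF3·OEt2 at −30 °C convert the lactol, which is far more reactive than the bicyclic acetal, into 13.

**Step 5 (enol silylation).** Some deprotonation at C8, or β-elimination of the C5 acetal oxygen from the lithium enolate before silylation, would lower the yield or give the regioisomeric enol ether.
Fallback, a regiospecific route through the α-iodo ketone, from 3 to 7: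
- TBSCl and imidazole silylate O8 of 3 to give the 2-iodo 4-O-TBS ether F12.
- Dess–Martin periodinane gives the 2-iodo-3-ulose F13.
- Zinc dust and Me3SiCl reduce the C6–I bond and silylate the zinc enolate in situ, giving 7 with the double bond fixed between C6 and C7.

**Step 13 (vinyl transfer and Claisen rearrangement).** Vinyl transfer to the hindered C5 hydroxyl may be slow, and the chair with the C6 substituent pseudo-axial may leak some Z alkene, since a simple vinyl ether lacks the extra substituent that enforces high E selectivity.
Fallback, an amide acetal Claisen rearrangement, from 17 to 20: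
- N,N-dimethylacetamide dimethyl acetal in xylene at 140 °C exchanges readily with hindered alcohols and rearranges through a more demanding chair to the (4E)-N,N-dimethylamide F14.
- Cp2Zr(H)Cl in THF reduces the tertiary amide to the aldehyde 20 without touching the lactone.

## Further compounds

F1 | step 19 | C1 primary alcohol from 20 | CC[Si](CC)(CC)OC[C@@H](O[Si](CC)(CC)CC)[C@H](O[Si](C)(C)C(C)(C)C)[C@@]1(O)CC(=O)O[C@H]1/C=C(\C)CCCO
F2 | step 19 | C1 primary iodide | CC[Si](CC)(CC)OC[C@@H](O[Si](CC)(CC)CC)[C@H](O[Si](C)(C)C(C)(C)C)[C@@]1(O)CC(=O)O[C@H]1/C=C(\C)CCCI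
F3 | step 19 | C10 aldehyde with C1 iodide | O=C[C@@H](O[Si](CC)(CC)CC)[C@H](O[Si](C)(C)C(C)(C)C)[C@@]1(O)CC(=O)O[C@H]1/C=C(\C)CCCI
F4 | step 19 | C10 methyl carbinol with C1 iodide | CC(O)[C@@H](O[Si](CC)(CC)CC)[C@H](O[Si](C)(C)C(C)(C)C)[C@@]1(O)CC(=O)O[C@H]1/C=C(\C)CCCI
F5 | step 19 | C10 methyl ketone with C1 iodide | CC(=O)[C@@H](O[Si](CC)(CC)CC)[C@H](O[Si](C)(C)C(C)(C)C)[C@@]1(O)CC(=O)O[C@H]1/C=C(\C)CCCI
F6 | step 19 | C1 triphenylphosphonium iodide of the C10 methyl ketone | CC(=O)[C@@H](O[Si](CC)(CC)CC)[C@H](O[Si](C)(C)C(C)(C)C)[C@@]1(O)CC(=O)O[C@H]1/C=C(\C)CCC[P+](c2ccccc2)(c2ccccc2)c2ccccc2.[I-]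
F7 | step 6 | 1,6-anhydro-4-O-(tert-butyldimethylsilyl)-β-D-xylo-hexopyranos-3-ulose (C6 hydroxy ketone) | C1O[C@H]2[C@H](O)C(=O)[C@@H](O[Si](C)(C)C(C)(C)C)[C@@H]1O2
F8 | step 6 | tert-butyl ester diol (C11–C12 on C7 from the α face) | C1O[C@H]2[C@H](O)[C@](O)(CC(=O)OC(C)(C)C)[C@@H](O[Si](C)(C)C(C)(C)C)[C@@H]1O2
F9 | step 6 | C7-hydroxy γ-lactone on the anhydropyranose | C1O[C@H]2[C@@H]3OC(=O)C[C@]3(O)[C@@H](O[Si](C)(C)C(C)(C)C)[C@@H]1O2
F10 | step 9 | phenyl 1-thiopyranoside with free C10 hydroxyl (C5 epimers) | OC[C@H]1OC(Sc2ccccc2)[C@@H]3OC(=O)C[C@]3(O[Si](C)(C)C)[C@H]1O[Si](C)(C)C(C)(C)C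
F11 | step 9 | pyranose lactol (C5 epimers) | OC[C@H]1OC(O)[C@@H]3OC(=O)C[C@]3(O[Si](C)(C)C)[C@H]1O[Si](C)(C)C(C)(C)C
F12 | step 5 | 1,6-anhydro-4-O-(tert-butyldimethylsilyl)-2-deoxy-2-iodo-β-D-galactopyranose | C1O[C@H]2[C@H](I)[C@@H](O)[C@@H](O[Si](C)(C)C(C)(C)C)[C@@H]1O2
F13 | step 5 | 1,6-anhydro-4-O-(tert-butyldimethylsilyl)-2-deoxy-2-iodo-β-D-xylo-hexopyranos-3-ulose | C1O[C@H]2[C@H](I)C(=O)[C@@H](O[Si](C)(C)C(C)(C)C)[C@@H]1O2
F14 | step 13 | (4E)-N,N-dimethylamide at C1 | CC[Si](CC)(CC)OC[C@@H](O[Si](CC)(CC)CC)[C@H](O[Si](C)(C)C(C)(C)C)[C@@]1(O)CC(=O)O[C@H]1/C=C(\C)CCC(=O)N(C)C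
A1 | alternative 1 | seco dialdehyde (C8 aldehyde, Z enal at C9, 7-O-methoxymethyl) | O=C[C@@]1(OCOC)CC(=O)O[C@H]1/C=C(\C)CC/C=C(/C)C=O
A2 | alternative 1 | ten-membered lactone-fused C8,C9-diol | C1C(=O)O[C@H]2/C=C(\C)CC/C=C(/C)[C@@H](O)[C@H](O)[C@@]12OCOC
A3 | alternative 2 | tert-butyl (tert-butyldimethylsilyl)glyoxylate | CC(C)(C)OC(=O)C(=O)[Si](C)(C)C(C)(C)C
A4 | alternative 2 | trimethylsilylethynylmagnesium bromide | C[Si](C)(C)C#C[Mg]Br
A5 | alternative 2 | (R)-3-(tert-butyldimethylsilyloxy)-2-(4-methoxybenzyloxy)propanal | O=C[C@H](OCc1ccc(OC)cc1)CO[Si](C)(C)C(C)(C)C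
A6 | alternative 2 | alkynyl glycolate aldol adduct | C[Si](C)(C)C#C[C@@](O[Si](C)(C)C(C)(C)C)(C(=O)OC(C)(C)C)[C@@H](O)[C@H](OCc1ccc(OC)cc1)CO[Si](C)(C)C(C)(C)C
A7 | alternative 3 | lactone-fused 2-methylcyclohexenone (7,8-O-isopropylidene) | O=C1C(C)=C[C@@H]2OC(=O)C[C@]2(OC(C)(C)O3)[C@H]13
A8 | alternative 3 | 1-methylcyclobutene | CC1=CCC1
A9 | alternative 3 | cis-anti-cis tricyclo[4.4.0.0(2,5)]decan-9-one photoadduct | O=C1[C@@]2(C)[C@@H]3CC[C@]3(C)[C@H]2[C@@H]4OC(=O)C[C@]4(OC(C)(C)O5)[C@H]15
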